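## The problem

The target 15 is a dibenzylbutyrolactone. A γ-lactone (O1, C2(=O), C3, C4, C5) carries a 4-hydroxy-3-methoxybenzyl arm (C7' and guaiacyl ring G) on C3 and a 4-hydroxy-3,5-dimethoxybenzyl arm (C7 and syringyl ring S) on C4. The three rings are joined only through the methylene groups C7' and C7 and are nowhere fused. There are two adjacent stereocentres, C3 (R) and C4 (R), with the two arms trans. C4 is not acidic and must be set absolutely and early. C3 is α to the lactone carbonyl, can be equilibrated, and prefers to sit trans to the C4 arm, so C4 can control C3. The two aryl rings differ by a single methoxy group, so each must be delivered to its own arm without any chance of crossover. Both rings carry a free phenol para to a benzylic CH2 (electron-rich and easily oxidised), and the lactone opens with hydroxide, so late intermediates should see neither oxidants nor prolonged aqueous base. The feature that the plan exploits lies in ring G. Numbered C1' (bearing C7') to C6', the unit C3'(OMe)–C4'(OH)–C5'(H) has the skeleton and oxidation pattern of methoxyacetone, and C2'–C1'–C6' with C7' is a 2-alkylmalondialdehyde. Ring G can therefore be assembled from two open-chain three-carbon pieces, with its phenol arriving unprotected.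

## Retrosynthesis

**15 ⇒ 14.** The O–CH2Ph bond on the ring S phenol is cut. One benzyl ether is the only protecting group the route needs: it endures Grignard formation, enolate chemistry, KOtBu and hot LiCl, and leaves by hydrogenolysis under neutral conditions that touch neither the lactone nor C3. Removing it earlier would expose a second phenoxide in the base steps. The forward step only has to be a clean hydrogenolysis.

**14 ⇒ 13.** The C3–H bond is replaced by C3–CO2Et. The ester makes C3 a soft, easily alkylated carbon, blocks enolisation at C3 while the arm is elaborated under base, and is removed by Krapcho dealkoxycarbonylation. At that moment C3 becomes an epimerisable CH and settles trans under the control of C4. The forward step must remove the ester without damaging the lactone and must end at the thermodynamic isomer.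

**13 ⇒ 10 + 11.** The C2'–C3' and C5'–C6' bonds of ring G are cut, leaving aminoacrolein 10 and methoxyacetone 11. The neighbouring cut at C3–C7' (alkylation with a vanillyl halide) would need a second protected phenol and a labile, electron-rich benzyl bromide. The ring construction instead delivers ring G with its phenol free and, in 13 and 14, distinguished from the still-benzylated ring S phenol. It also places all variation of ring G in one late step. The precursor is simpler by a whole aromatic ring. The forward reaction must form two C–C bonds and aromatise without attacking the quaternary lactone ester.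

**10 ⇒ 9.** The aminomethylene carbon is removed from the α-carbon of aldehyde 9. A formamide aminal ester supplies this carbon at the correct oxidation level. The step asks for a single enolisable position, which holds because C3 is quaternary.

**9 ⇒ 7 + 8.** The C3–C7' bond is cut. Acrolein 8 supplies C7', C1' and one ortho CH of ring G, and it adds to the malonate-type lactone ester 7 under catalytic base. The new quaternary centre forms anti to the C4 arm, but its configuration is immaterial in the end because step 7 resets C3.

**7 ⇒ 5 + 2 (through 6).** The C7–aryl bond is cut. The arylmagnesium bromide 6, with catalytic CuI, opens the doubly activated cyclopropane 5 at its CH2. Ring S is attached without a benzylic halide and the C4 stereocentre is not touched.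

**5 ⇒ 3 + 4, and 2 ⇒ 1.** The two cyclopropane bonds to the malonate carbon and the lactone acyl–O bond are cut, giving (R)-epichlorohydrin 3 and diethyl malonate 4. Compound 3 is the only source of absolute configuration. Aryl bromide 2 is the benzyl ether of commercial bromophenol 1.

## Roads not taken

**Alternative 1:** The lactone C2–C3 bond is cut. The precursor is the Se-phenyl selenocarbonate A1, in which C5–O carries the PhSe–C(=O) group and C3=C7' is a styrene double bond of ring G. With (Me3Si)3SiH and AIBN, the alkoxycarbonyl radical adds 5-exo to C3, and the benzylic C7' radical is reduced by the silane to give the bis-benzyl ether A2.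
- Merits: the lactone ring and the C3 stereocentre form in one neutral step, no activating ester has to be removed, and both aryl rings come from ordinary aromatic building blocks.
- Weak points: the C4 stereocentre of A1 must first be built enantioselectively in an acyclic chain (for instance by an auxiliary-controlled alkylation), which costs several steps. The trans preference of a 5-exo closure onto a 1,2-disubstituted alkene is usually modest. Selenium reagents are needed.
- Comparison: the cis isomer could be equilibrated at C3, so selectivity is not fatal, and the key step is closer to precedent than the benzannulation chosen here. Against that, the chosen plan takes C4 from (R)-epichlorohydrin in one step and carries only one protecting group.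

**Alternative 2:** The C7–ring S and C3–C7' bonds are cut in one operation. The arylcopper species from Grignard reagent 6 and catalytic CuI opens cyclopropane 5, and the released enolate is benzylated in the same flask by 4-(benzyloxy)-3-methoxybenzyl bromide A4 to give A3. Krapcho reaction and double hydrogenolysis would finish the synthesis.
- Merits: this is the shortest road to the target, about three steps fewer than the chosen plan, and every step has close precedent.
- Weak points: any excess of 6 couples with A4 under copper catalysis, so the stoichiometry of the one-flask trap is delicate. Magnesium enolates of malonate type alkylate sluggishly. A4 is an electron-rich benzyl bromide of limited stability. Both phenols end up under the same protecting group.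
- Comparison: for this one target, Alternative 2 is the more economical route. The chosen plan offers in return a ring G built last from the common intermediate 10 (so analogues or labelled rings come from a different ketone), no vanillyl halide, and intermediates 13 and 14 in which the two phenols are already differentiated.

**Alternative 3:** Both C–O bonds of O1 are cut, leading back to the prochiral cyclobutanone A5. A Baeyer–Villiger monooxygenase inserts oxygen next to one enantiotopic CH2 and gives the (4R)-lactone A6. Enolate benzylation of A6 with A4 would then lead to A2.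
- Merits: C4 is set catalytically from an achiral precursor with O2 as oxidant, and no ester activation or decarboxylation is needed.
- Weak points: the sense and level of enantioselection for this bulky, electron-rich substrate cannot be predicted and would require enzyme screening. A5 has to be made first (ketene cycloaddition and dechlorination). The key step sets only C4, so C3 still needs a separate alkylation with A4.
- Comparison: overall length is similar to the chosen plan. The chosen plan relies on the chiral pool for C4, so its enantiopurity is limited only by that of 3 and by the regioselectivity of the first malonate attack, and it needs no biocatalyst.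

Key step: step 6

Assumptions on the chemistry:
- In step 6 the first C–C bond is taken to form at the methyl carbon of methoxyacetone, which defines intermediate 12. The other order of events would pass through an isomeric aminodienone and end in the same phenol 13.
- Lactone ester 7 is configurationally labile at C3 and is carried forward as its mixture of C3 epimers.

## Route

Step 1
Reactants: 1 4-bromo-2,6-dimethoxyphenol
Product: 2 2-(benzyloxy)-5-bromo-1,3-dimethoxybenzene
Conditions: BnBr, K2CO3, DMF, 60 °C
Reagents that add atoms: benzyl bromide, BrCc1ccccc1
Why: Williamson etherification of the phenol; the aryl bromide is inert to carbonate, and the benzyl ether should survive every later step until the final hydrogenolysis.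

Step 2
Reactants: 3 (R)-epichlorohydrin; 4 diethyl malonate
Product: 5 ethyl (1S,5R)-2-oxo-3-oxabicyclo[3.1.0]hexane-1-carboxylate
Conditions: NaOEt, EtOH, 0 °C then reflux
Reagents that add atoms: none
Why: Known tandem alkylation–cyclopropanation–lactonisation: the malonate anion opens the epoxide at its CH2, the alkoxide recloses onto CH2Cl, and the malonate carbanion opens the new epoxide at the stereogenic carbon in a 3-exo-tet SN2 reaction with inversion before the alkoxide lactonises onto the cis ester. (R)-Epichlorohydrin should thereby give the (1S,5R) lactone, whose C5 becomes C4 (R) of the target.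

Step 3
Reactants: 2 2-(benzyloxy)-5-bromo-1,3-dimethoxybenzene; 5 ethyl (1S,5R)-2-oxo-3-oxabicyclo[3.1.0]hexane-1-carboxylate
Product: 7 ethyl (4R)-4-[4-(benzyloxy)-3,5-dimethoxybenzyl]-2-oxotetrahydrofuran-3-carboxylate (mixture of C3 epimers), via arylmagnesium bromide 6 (not isolated)
Conditions: Mg, I2 (cat.), THF, 50 °C; then CuI (10 mol %), 5, THF, −30 to 0 °C; 1 M HCl
Reagents that add atoms: none
Why: Copper-catalysed (CuI) homoconjugate addition of an aryl Grignard reagent to a doubly activated cyclopropane, which opens it by SN2 attack at the unsubstituted CH2 and forms the C7–aryl bond. The stereocentre is not touched and becomes C4 (R); C3 is protonated on work-up and is labile.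

Step 4
Reactants: 7 ethyl (4R)-4-[4-(benzyloxy)-3,5-dimethoxybenzyl]-2-oxotetrahydrofuran-3-carboxylate; 8 acrolein
Product: 9 ethyl (3R,4R)-4-[4-(benzyloxy)-3,5-dimethoxybenzyl]-2-oxo-3-(3-oxopropyl)tetrahydrofuran-3-carboxylate
Conditions: acrolein (1.5 equiv), DBU (5 mol %), THF, −20 to 0 °C
Reagents that add atoms: none
Why: Base-catalysed Michael addition of a malonate-type CH acid to acrolein forms C3–C7'. The enolate is attacked on the face anti to the C4 arylmethyl group, which should give the (3R) quaternary centre; any C3 epimer converges later because C3 is reset in step 7.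

Step 5
Reactants: 9 ethyl (3R,4R)-4-[4-(benzyloxy)-3,5-dimethoxybenzyl]-2-oxo-3-(3-oxopropyl)tetrahydrofuran-3-carboxylate
Product: 10 ethyl (3R,4R)-4-[4-(benzyloxy)-3,5-dimethoxybenzyl]-3-[(2E)-3-(dimethylamino)-2-formylprop-2-en-1-yl]-2-oxotetrahydrofuran-3-carboxylate
Conditions: tert-butoxybis(dimethylamino)methane (1.5 equiv), toluene, 70 °C
Reagents that add atoms: tert-butoxybis(dimethylamino)methane, CN(C)C(OC(C)(C)C)N(C)C
Why: α-Aminomethylenation of an enolisable aldehyde by a formamide aminal ester gives the push–pull 2-substituted 3-(dimethylamino)acrolein, with the amino group anti to the formyl group (E). The only other α-carbon in the molecule, C3, is quaternary and cannot react.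

Step 6
Reactants: 10 ethyl (3R,4R)-4-[4-(benzyloxy)-3,5-dimethoxybenzyl]-3-[(2E)-3-(dimethylamino)-2-formylprop-2-en-1-yl]-2-oxotetrahydrofuran-3-carboxylate; 11 methoxyacetone
Product: 13 ethyl (3R,4R)-4-[4-(benzyloxy)-3,5-dimethoxybenzyl]-3-(4-hydroxy-3-methoxybenzyl)-2-oxotetrahydrofuran-3-carboxylate, via aminodienone 12 (not isolated)
Conditions: 11 (3 equiv), KOtBu (3.5 equiv), THF, 0 °C; then 10, 0 to 60 °C; AcOH quench
Reagents that add atoms: none
Why: KOtBu converts methoxyacetone into its enolates; aldol addition of the methyl-side enolate to the formyl carbon of the vinylogous formamide and E1cB loss of water give aminodienone 12 (bond C5'–C6'). A second deprotonation at the CH2OMe carbon gives a 1-amino-hexatrienolate, and the push–pull character of 12 lowers the barrier to E/Z isomerisation of its central double bond so that the s-cis,Z arrangement needed for closure can be reached. Ring G then closes as a six-membered carbocycle by disrotatory 6π-electrocyclisation of the trienolate (equivalent in outcome to a 6-endo-trig attack of the enolate carbon on the aminomethylene carbon), forming C2'–C3'. E1cB loss of dimethylamine and tautomerisation give the phenoxide, and aromatisation makes the sequence irreversible. The closest known reaction type is the [3+3] benzannulation of ketones having two enolisable α-positions with vinamidinium salts or 3-(dimethylamino)acroleins to give para-substituted phenols, of which an α-alkoxy ketone partner is a less common member. No stereocentre is formed, and C3, being quaternary, cannot be enolised or epimerised by the base. The selectivity needed is constitutional only: the dielectrophile is symmetric about the carbon bearing C7', so both orientations of the unsymmetrical ketone end in the same 4-alkyl-2-methoxyphenol, and excess ketone suppresses twofold condensation. Chemoselectivity against the ester and lactone carbonyls rests on their shielding by the quaternary C3 and on the poor nucleophilicity of tert-butoxide.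

Step 7
Reactants: 13 ethyl (3R,4R)-4-[4-(benzyloxy)-3,5-dimethoxybenzyl]-3-(4-hydroxy-3-methoxybenzyl)-2-oxotetrahydrofuran-3-carboxylate
Product: 14 (3R,4R)-4-[4-(benzyloxy)-3,5-dimethoxybenzyl]-3-(4-hydroxy-3-methoxybenzyl)dihydrofuran-2(3H)-one
Conditions: LiCl (4 equiv), H2O (2 equiv), DMSO, 150 °C, under N2
Reagents that add atoms: none
Why: Krapcho dealkoxycarbonylation: chloride dealkylates the ethyl ester, the carboxylate loses CO2 and the lactone enolate is protonated. At 150 °C with basic lithium salts present, C3 should equilibrate to the more stable 3,4-trans (3R) isomer under the control of C4.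

Step 8
Reactants: 14 (3R,4R)-4-[4-(benzyloxy)-3,5-dimethoxybenzyl]-3-(4-hydroxy-3-methoxybenzyl)dihydrofuran-2(3H)-one
Product: 15 (3R,4R)-3-(4-hydroxy-3-methoxybenzyl)-4-(4-hydroxy-3,5-dimethoxybenzyl)dihydrofuran-2(3H)-one
Conditions: H2 (1 atm), 10% Pd/C, EtOAc–EtOH, rt
Reagents that add atoms: none
Why: Hydrogenolysis of an aryl benzyl ether over Pd/C; the lactone, the phenols and the benzylic C–C bonds are inert under these neutral conditions, and C3 is not epimerised.

## Compound list

1 | 4-bromo-2,6-dimethoxyphenol | COc1cc(Br)cc(OC)c1O | starting material
2 | 2-(benzyloxy)-5-bromo-1,3-dimethoxybenzene | COc1cc(Br)cc(OC)c1OCc1ccccc1 | intermediate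
3 | (R)-epichlorohydrin | ClC[C@H]1CO1 | starting material
4 | diethyl malonate | CCOC(=O)CC(=O)OCC | starting material
5 | ethyl (1S,5R)-2-oxo-3-oxabicyclo[3.1.0]hexane-1-carboxylate | CCOC(=O)[C@]12C[C@H]1COC2=O | intermediate
6 | [4-(benzyloxy)-3,5-dimethoxyphenyl]magnesium bromide | COc1cc([Mg]Br)cc(OC)c1OCc1ccccc1 | intermediate
7 | ethyl (4R)-4-[4-(benzyloxy)-3,5-dimethoxybenzyl]-2-oxotetrahydrofuran-3-carboxylate (C3 epimers) | CCOC(=O)C1C(=O)OC[C@@H]1Cc1cc(OC)c(OCc2ccccc2)c(OC)c1 | intermediate
8 | acrolein | C=CC=O | starting material
9 | ethyl (3R,4R)-4-[4-(benzyloxy)-3,5-dimethoxybenzyl]-2-oxo-3-(3-oxopropyl)tetrahydrofuran-3-carboxylate | CCOC(=O)[C@]1(CCC=O)C(=O)OC[C@@H]1Cc1cc(OC)c(OCc2ccccc2)c(OC)c1 | intermediate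
10 | ethyl (3R,4R)-4-[4-(benzyloxy)-3,5-dimethoxybenzyl]-3-[(2E)-3-(dimethylamino)-2-formylprop-2-en-1-yl]-2-oxotetrahydrofuran-3-carboxylate | CCOC(=O)[C@]1(C/C(C=O)=C\N(C)C)C(=O)OC[C@@H]1Cc1cc(OC)c(OCc2ccccc2)c(OC)c1 | intermediate
11 | methoxyacetone | COCC(C)=O | starting material
12 | ethyl (3R,4R)-4-[4-(benzyloxy)-3,5-dimethoxybenzyl]-3-[(2E,3E)-2-[(dimethylamino)methylidene]-6-methoxy-5-oxohex-3-en-1-yl]-2-oxotetrahydrofuran-3-carboxylate | CCOC(=O)[C@]1(C/C(=C\N(C)C)/C=C/C(=O)COC)C(=O)OC[C@@H]1Cc1cc(OC)c(OCc2ccccc2)c(OC)c1 | intermediate
13 | ethyl (3R,4R)-4-[4-(benzyloxy)-3,5-dimethoxybenzyl]-3-(4-hydroxy-3-methoxybenzyl)-2-oxotetrahydrofuran-3-carboxylate | CCOC(=O)[C@]1(Cc2ccc(O)c(OC)c2)C(=O)OC[C@@H]1Cc1cc(OC)c(OCc2ccccc2)c(OC)c1 | intermediate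
14 | (3R,4R)-4-[4-(benzyloxy)-3,5-dimethoxybenzyl]-3-(4-hydroxy-3-methoxybenzyl)dihydrofuran-2(3H)-one | COc1cc(C[C@H]2C(=O)OC[C@@H]2Cc2cc(OC)c(OCc3ccccc3)c(OC)c2)ccc1O | intermediate
15 | (3R,4R)-3-(4-hydroxy-3-methoxybenzyl)-4-(4-hydroxy-3,5-dimethoxybenzyl)dihydrofuran-2(3H)-one | COc1cc(C[C@H]2C(=O)OC[C@@H]2Cc2cc(OC)c(O)c(OC)c2)ccc1O | target

## Step count and risks

Total: 8 steps. Longest linear sequence: 7 steps (3 and 4 → 5 → 7 → 9 → 10 → 13 → 14 → 15; the branch from 1 through 2 is equally long).

**Step 6 (key step).**
- Slow first condensation: the formyl group of a vinylogous formamide is a weak electrophile, so self-condensation of methoxyacetone may outrun it.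
- Stalling at 12: the second closure fails if the central double bond does not isomerise.
- Fragmentation: the amino group can push electrons through the enal and expel the stabilised lactone-ester enolate from C7' (a retro-Michael process).
- Attack of tert-butoxide on the ester: this would strip the ethoxycarbonyl group early and expose an enolisable C3.
- Fallback: give up the ring construction and bring in ring G ready-made. Setting out from lactone ester 7, the sodium enolate (NaH, THF–DMF, 0 °C) would be benzylated with bromide A4 to give ethyl (3R,4R)-3-[4-(benzyloxy)-3-methoxybenzyl]-4-[4-(benzyloxy)-3,5-dimethoxybenzyl]-2-oxotetrahydrofuran-3-carboxylate F1 (constitutionally the compound A3). Dealkoxycarbonylation under the conditions of step 7 would give (3R,4R)-3-[4-(benzyloxy)-3-methoxybenzyl]-4-[4-(benzyloxy)-3,5-dimethoxybenzyl]dihydrofuran-2(3H)-one F2, and hydrogenolysis of both benzyl ethers over Pd/C would return to the route at target 15.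

**Step 5.**
- The basic, warm conditions may cause self-aldol condensation of the aliphatic aldehyde, or retro-Michael loss of acrolein from its enolate, before the α-carbon is captured.
- Fallback: formylate a preformed enol derivative under non-basic conditions. Setting out from aldehyde 9, Me3SiOTf and Et3N in CH2Cl2 at 0 °C would give ethyl (3R,4R)-4-[4-(benzyloxy)-3,5-dimethoxybenzyl]-2-oxo-3-[3-(trimethylsilyloxy)prop-2-en-1-yl]tetrahydrofuran-3-carboxylate F3 (E/Z mixture). Its reaction with (chloromethylene)dimethyliminium chloride in CH2Cl2 at 0 °C (Vilsmeier C-formylation of a silyl enol ether; the cold conditions should spare the electron-rich ring S), followed by bicarbonate work-up, would return to the route at 10.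

**Step 4.**
- Acrolein may polymerise under base, and the product aldehyde may undergo aldol reaction with the enolate of 7, eroding the Michael adduct.
- Fallback: alkylate instead of adding conjugately. Setting out from 7, NaH in DMF followed by commercial 2-(2-bromoethyl)-1,3-dioxolane (BrCCC1OCCO1) at 50 °C would give ethyl (3R,4R)-4-[4-(benzyloxy)-3,5-dimethoxybenzyl]-3-[2-(1,3-dioxolan-2-yl)ethyl]-2-oxotetrahydrofuran-3-carboxylate F4. Acetal hydrolysis with aqueous HCl in THF would return to the route at 9.

**Step 7.**
- Kinetic protonation anti to the C4 arm may leave some cis isomer, chloride may open the lactone at C5, and the free phenol may be oxidised in hot DMSO.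
- Fallback: replace nucleophilic dealkylation by hydrolysis and thermal decarboxylation. Setting out from 13, LiOH in THF–H2O under N2 would cleave the ester (and open the lactone). Acidification with HCl would reclose the ring to (4R)-4-[4-(benzyloxy)-3,5-dimethoxybenzyl]-3-(4-hydroxy-3-methoxybenzyl)-2-oxotetrahydrofuran-3-carboxylic acid F5 (C3 epimers). Heating in toluene at 110 °C would expel CO2, and brief treatment with DBU would equilibrate C3 to the trans isomer, returning to the route at 14.

## Further compounds

F1 | step 6 | ethyl (3R,4R)-3-[4-(benzyloxy)-3-methoxybenzyl]-4-[4-(benzyloxy)-3,5-dimethoxybenzyl]-2-oxotetrahydrofuran-3-carboxylate | CCOC(=O)[C@]1(Cc2ccc(OCc3ccccc3)c(OC)c2)C(=O)OC[C@@H]1Cc1cc(OC)c(OCc2ccccc2)c(OC)c1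
F2 | step 6 | (3R,4R)-3-[4-(benzyloxy)-3-methoxybenzyl]-4-[4-(benzyloxy)-3,5-dimethoxybenzyl]dihydrofuran-2(3H)-one | COc1cc(C[C@H]2C(=O)OC[C@@H]2Cc2cc(OC)c(OCc3ccccc3)c(OC)c2)ccc1OCc1ccccc1
F3 | step 5 | ethyl (3R,4R)-4-[4-(benzyloxy)-3,5-dimethoxybenzyl]-2-oxo-3-[3-(trimethylsilyloxy)prop-2-en-1-yl]tetrahydrofuran-3-carboxylate (E/Z mixture) | CCOC(=O)[C@]1(CC=CO[Si](C)(C)C)C(=O)OC[C@@H]1Cc1cc(OC)c(OCc2ccccc2)c(OC)c1
F4 | step 4 | ethyl (3R,4R)-4-[4-(benzyloxy)-3,5-dimethoxybenzyl]-3-[2-(1,3-dioxolan-2-yl)ethyl]-2-oxotetrahydrofuran-3-carboxylate | CCOC(=O)[C@]1(CCC2OCCO2)C(=O)OC[C@@H]1Cc1cc(OC)c(OCc2ccccc2)c(OC)c1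
F5 | step 7 | (4R)-4-[4-(benzyloxy)-3,5-dimethoxybenzyl]-3-(4-hydroxy-3-methoxybenzyl)-2-oxotetrahydrofuran-3-carboxylic acid (C3 epimers) | OC(=O)C1(Cc2ccc(O)c(OC)c2)C(=O)OC[C@@H]1Cc1cc(OC)c(OCc2ccccc2)c(OC)c1
A1 | alternative 1 | O-[(2R,3E)-2-[4-(benzyloxy)-3,5-dimethoxybenzyl]-4-[4-(benzyloxy)-3-methoxyphenyl]but-3-en-1-yl] Se-phenyl carbonoselenoate | O=C([Se]c1ccccc1)OC[C@H](Cc1cc(OC)c(OCc2ccccc2)c(OC)c1)/C=C/c1ccc(OCc2ccccc2)c(OC)c1
A2 | alternative 1 | (3R,4R)-3-[4-(benzyloxy)-3-methoxybenzyl]-4-[4-(benzyloxy)-3,5-dimethoxybenzyl]dihydrofuran-2(3H)-one | COc1cc(C[C@H]2C(=O)OC[C@@H]2Cc2cc(OC)c(OCc3ccccc3)c(OC)c2)ccc1OCc1ccccc1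
A3 | alternative 2 | ethyl (3R,4R)-3-[4-(benzyloxy)-3-methoxybenzyl]-4-[4-(benzyloxy)-3,5-dimethoxybenzyl]-2-oxotetrahydrofuran-3-carboxylate | CCOC(=O)[C@]1(Cc2ccc(OCc3ccccc3)c(OC)c2)C(=O)OC[C@@H]1Cc1cc(OC)c(OCc2ccccc2)c(OC)c1
A4 | alternative 2 | 4-(benzyloxy)-3-methoxybenzyl bromide | COc1cc(CBr)ccc1OCc1ccccc1
A5 | alternative 3 | 3-[4-(benzyloxy)-3,5-dimethoxybenzyl]cyclobutan-1-one | O=C1CC(Cc2cc(OC)c(OCc3ccccc3)c(OC)c2)C1
A6 | alternative 3 | (4R)-4-[4-(benzyloxy)-3,5-dimethoxybenzyl]dihydrofuran-2(3H)-one | O=C1C[C@@H](Cc2cc(OC)c(OCc3ccccc3)c(OC)c2)CO1
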